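Readings and results are simulated for an exercise, noise included.

1. At early times E drops fast by about the D charged and Q then climbs steadily, so I read D as a cycle and assume that each E converted finally costs one L. This is a guess, since no run shows L or varies its charge.

all flasks: E 1.4 M; L 1.12 M

| charge | D | remark |
|---|---|---|
| Sunday's | 250 mM | run made earlier |
| Saturday's | 400 mM | run made earlier |
| flask | 180 mM |  |

| run | time / h | Q / % | E / % |
|---|---|---|---|
| Sunday's | 0.667 | 9.2 | 73.7 |
| Sunday's | 1.33 | 18.8 | 63.7 |
| Sunday's | 2.00 | 28.4 | 54.4 |
| Sunday's | 3.00 | 41.9 | 40.7 |
| Sunday's | 4.00 | 52.0 | 30.1 |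
| Saturday's | 0.667 | 15.3 | 57.3 |
| Saturday's | 1.33 | 29.6 | 42.9 |
| Saturday's | 2.00 | 44.1 | 27.8 |
| Saturday's | 3.00 | 58.3 | 14.3 |
| Saturday's | 4.00 | 64.7 | 8.5 |

(standard deviation of a reading: 0.3 percentage points)

- apparent order in D when 50% of the E are converted (percent change of the rate of making Q for one percent more D charged)
- apparent order in L when 50% of the E are converted (percent change of the rate of making Q for one percent more L charged)

2. My number is the L demand, the E converted so far divided by the L charged, which for the flask at the asked conversion is 0.625. It says what part of the L charge the cycle has claimed.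

3. I test it on both runs. In the readings, Saturday's Q rate drops to 0.656 of its value after 2.00 h, at a demand of 0.902. Sunday's drops to 0.748 after 3.00 h, at a smaller demand of 0.741. One number is therefore not enough: in these readings Sunday's run, with less D, bends earlier in demand, as if L also leaves with time.

4. The flask has still less D, so I expect its bend near 0.625. In my reckoning, a little more D in this flask reaches the asked conversion sooner and with more L left, which puts my order in D above one and my order in L near 0.5. The forecast differs on D, with 1 in D and 0.4 in L, placing the flask “near the knee, so the order in L is modest and uncertain”.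

5. The flask gives 1.3 in D and 0.47 in L.

    E + D → G (k = 0.589 L mol⁻¹ min⁻¹)
    L + G → Z (k = 1.73 L mol⁻¹ min⁻¹)
    Z → D + Q (k = 0.0141 min⁻¹)
    L → X (k = 0.00383 min⁻¹)

In the flask at 1.86 h, L enters Z 1.6 times as fast as it turns into X. At 3.00 h the flask's demand is 0.543 while 85.1% of the L charged is gone, with X at 0.353 M, and by 6.00 h L, the limiting reagent, stands at 0% with E at 36%.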